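**Retrosynthetic overview**
1. Target 10 is cut at the C2–C1' bond: chromone C2 is used as a carbanion (a β-acylvinyl, d3 zinc reagent) and joined to 1-bromopentadecane. In normal reactivity both carbons are electrophilic.
2. The 5-OH is masked only inside the coupling flask, as a trimethylsilyl ether that falls off on acidic work-up.
3. 5-Hydroxychromone 4 is cut to 2',6'-dihydroxyacetophenone 1 plus a one-carbon unit (DMF-DMA) through an enaminone.
4. Ring order: the benzene ring is bought, the pyranone ring is closed in step 1, and the side chain is attached last.

Assumption: the target SMILES has no stereocentre and no stereogenic double bond, so the compound is achiral and no stereocontrol is needed.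

**Route**

Step 1
Reactants: 1 2',6'-dihydroxyacetophenone; 2 N,N-dimethylformamide dimethyl acetal
Product: 4 5-hydroxy-4H-chromen-4-one, via enaminone 3 (not isolated)
Conditions: 2 (1.5 equiv), PhMe, 80 °C, 3 h; evaporate; conc. HCl, CH2Cl2, 40 °C, 2 h
Reagents that add atoms: N,N-dimethylformamide dimethyl acetal 2, COC(OC)N(C)C (supplies C2 of the chromone)
Why: Condensation of the methyl ketone with the amide acetal gives the (E)-enaminone, and acid then drives intramolecular oxa-Michael addition of one phenol and loss of dimethylamine (enaminone route to chromones), while the second phenol stays free as the hydrogen-bonded 5-OH; no stereocentre is formed.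

Step 2
Reactants: 4 5-hydroxy-4H-chromen-4-one; 5 chlorotrimethylsilane; 6 1-bromopentadecane
Product: 10 5-hydroxy-2-pentadecyl-4H-chromen-4-one, via silyl ether 7 (not isolated), via chromonylzinc chloride 8 (not isolated), via silylated coupling product 9 (not isolated)
Conditions: 4 (1.3 equiv), NaH (1.35 equiv), THF, 0 °C; 5 (1.4 equiv), 0 °C to rt; TMPZnCl·LiCl (1.7 equiv), THF, 25 °C, 1 h; 6 (1.0 equiv), Pd2(dba)3 (2 mol%), PCyp3 (8 mol%), N-methylimidazole (1.2 equiv), THF/NMP 2:1, 80 °C, 14 h; 1 M HCl, rt, 30 min
Reagents that add atoms: 1-bromopentadecane 6, CCCCCCCCCCCCCCCBr (pentadecyl group of 9 and 10); chlorotrimethylsilane 5, C[Si](C)(C)Cl (Me3Si carried in 7, 8 and 9 only); TMPZnCl·LiCl, CC1(C)CCCC(C)(C)N1[Zn]Cl.[Li+].[Cl-] (ZnCl carried in 8 only)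
Why: Proposed new method: with the phenol capped as its silyl ether so that no metal phenoxide sits on the C4 carbonyl, TMPZnCl·LiCl removes the most acidic ring proton (C2–H, next to the ring oxygen) in a deprotonative zincation of the kind established for chromone and its alkoxy derivatives, giving a β-acylvinyl (d3) zinc reagent; Pd(0)/PCyp3 then adds oxidatively to the primary alkyl bromide, zinc-to-palladium transmetalation (helped by N-methylimidazole) and reductive elimination outrun β-hydride elimination with this bulky electron-rich phosphine, and aqueous acid cleaves the labile aryl silyl ether; the closest known reaction type is the Negishi cross-coupling of aryl- and alkenylzinc halides with unactivated primary alkyl bromides, the new element being its use on a TMP-zincated chromone; no stereocentre is formed.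

**Compound list**
1 | 2',6'-dihydroxyacetophenone (1-(2,6-dihydroxyphenyl)ethan-1-one) | CC(=O)c1c(O)cccc1O | starting material
2 | N,N-dimethylformamide dimethyl acetal | COC(OC)N(C)C | starting material
3 | (E)-1-(2,6-dihydroxyphenyl)-3-(dimethylamino)prop-2-en-1-one | CN(C)/C=C/C(=O)c1c(O)cccc1O | intermediate
4 | 5-hydroxy-4H-chromen-4-one | O=c1ccoc2cccc(O)c12 | intermediate
5 | chlorotrimethylsilane | C[Si](C)(C)Cl | starting material
6 | 1-bromopentadecane | CCCCCCCCCCCCCCCBr | starting material
7 | 5-(trimethylsilyloxy)-4H-chromen-4-one | C[Si](C)(C)Oc1cccc2occc(=O)c12 | intermediate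
8 | chloro[4-oxo-5-(trimethylsilyloxy)-4H-chromen-2-yl]zinc (LiCl complex in solution) | C[Si](C)(C)Oc1cccc2oc([Zn]Cl)cc(=O)c12 | intermediate
9 | 2-pentadecyl-5-(trimethylsilyloxy)-4H-chromen-4-one | CCCCCCCCCCCCCCCc1cc(=O)c2c(O[Si](C)(C)C)cccc2o1 | intermediate
10 | 5-hydroxy-2-pentadecyl-4H-chromen-4-one (achiral) | CCCCCCCCCCCCCCCc1cc(=O)c2c(O)cccc2o1 | target

**Summary**
Total step count: 2. Longest linear sequence: 2 steps (1 → 4 → 10).

The route has only two steps, so both are ranked here, most risky first.

Step 2 is the main risk. The weak point is the sp2–sp3 coupling of the electron-poor chromonylzinc reagent with an alkyl bromide that carries β-hydrogens: slow transmetalation or β-hydride elimination would give pentadecene and recovered chromone. The fallback sets out from zinc reagent 8 in the flask and reverses the polarity of the same bond. Instead of adding 6, 8 is quenched with iodine (THF, 0 °C) and worked up with aqueous Na2S2O3 and dilute HCl, which also removes the silyl group, to give 5-hydroxy-2-iodo-4H-chromen-4-one F1. Separately, 6 is converted with zinc dust and LiCl (THF, 50 °C) into pentadecylzinc bromide F2. F1 is then coupled with F2 (2.5 equiv, slow addition, Pd(OAc)2/SPhos, THF, rt), a well-precedented alkylzinc–vinyl iodide Negishi coupling that tolerates the free phenol. The fallback comes back to the route at target 10.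

Step 1 is the lesser risk. The amide acetal can O-methylate the phenol that is not hydrogen-bonded to the ketone, or the enaminone can cyclise incompletely. The fallback sets out from 1 and uses a Claisen C-formylation instead: ethyl formate (excess) with NaH (4 equiv) in THF at 0 °C to rt, then acidic work-up, gives 2,5-dihydroxychroman-4-one (racemic cyclic hemiacetal) F3. F3 is dehydrated with conc. HCl in AcOH at 80 °C. The fallback comes back to the route at 4.

**Further compounds**
F1 | step 2 | 5-hydroxy-2-iodo-4H-chromen-4-one | O=c1cc(I)oc2cccc(O)c12
F2 | step 2 | pentadecylzinc bromide | CCCCCCCCCCCCCCC[Zn]Br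
F3 | step 1 | 2,5-dihydroxychroman-4-one (racemic hemiacetal) | O=C1CC(O)Oc2cccc(O)c12
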